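Assumption: (triisopropylsilyloxy)acetaldehyde (10) is taken to be a catalogue reagent, like its tert-butyldimethylsilyl analogue.

## Structural features

The target is a tetrahydrofuran (O1, C2, C3, C4, C5) with a 3,4,5-trimethoxyphenyl ring on C2, a hydroxymethyl group on C3 and a (3-hydroxy-4,5-dimethoxyphenyl)methyl group on C4; C5 is an unsubstituted CH2. C2, C3 and C4 are contiguous stereocentres of configuration 2R,3S,4S: the aryl group on C2 is trans to the CH2OH on C3, and the substituents on C3 and C4 are cis. The C2–O1 bond is a benzylic ether beside an electron-rich ring, so it can ionise under acid (loss of the C2 configuration) and can be opened by prolonged hydrogenolysis. The free phenol is oxidisable and has to be masked for most of the route. The real difficulty is the 3,4-cis relation: it is the less stable arrangement, so it cannot be reached by equilibration or by the usual trans-selective alkylation of a five-membered ring. The 2,3-trans relation is easier, because a group entering at C2 prefers the face away from the C3 substituent. The key step exploits the fact that removing C2 and joining O1 directly to C3 leaves an oxetane (O1, C3, C4, C5) that still holds both cis centres; re-inserting C2 between O1 and C3 by a 1,2-shift restores the five-membered ring. That carbon arrives as the carbon of an ester-bearing carbene, so C2 is first a CH–CO2R unit that can later be exchanged for the aryl ring.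

## Logic of the disconnections

24 is traced back to 23 and then to 22 by cutting the phenolic O–CH2Ph bond and the O–Si bond. The phenol and the primary alcohol must be masked through base, carbene and photoredox chemistry. The demand on the forward steps is that fluoride touches nothing else and that hydrogenolysis stops at the aryl benzyl ether without opening the C2–O1 bond.

22 is cut at the C2–aryl bond into 20 and 21. This turns the aryl-bearing stereocentre into a carboxyl-bearing carbon, which a carbene can deliver, and removes one ring and one stereocentre from the problem. The forward step must trap a planar C2 radical on the ring face opposite the cis C3/C4 substituents.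

20 goes back to 19, and 19 is cut at O1–C2 and C2–C3 into 15 and 16. Taking out one ring atom reduces the tetrahydrofuran to a four-membered ring whose two stereocentres are those of an aldol product. The forward step must make the substituted oxetane carbon, not the ring CH2, migrate to the ylide carbon, and must do so with retention.

15 is cut at the O1–C5 bond and leads through 14 to 13. Closing the ring from the secondary oxygen onto the primary carbon leaves both stereocentres untouched, so a syn 1,3-diol becomes the cis oxetane. The forward step is a four-membered closure by an alkoxide that sits next to a silyl ether; the silyl group is therefore triisopropylsilyl, which transfers far more slowly to a neighbouring alkoxide than a smaller silyl group, and which is also a poor donor towards the carbene in the key step.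

13 goes back to 12, and 12 is cut at the C3–C4 bond into 9 and 10. One aldol addition creates the only skeletal C–C bond between the two stereocentres and sets both under auxiliary control. The forward step needs a Z-enolate and a closed transition state so that the syn isomer of the correct absolute configuration forms.

9 is cut at the N–acyl bond into 6 and 7; 6 is cut at the benzylic C–C bond into 2 and 3; 2 is cut at the O–benzyl bond to 1. These are simple attachments. The only demand is that the two-carbon homologation of 2 uses a reduction that does not cleave the benzyl ether.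

## Other disconnections considered

Alternative 1: The cut runs through O1–C2 and C3–C4, so the ring comes from vinylethylene carbonate A1 and the arylidene malonate A2. Pd2(dba)3 with a chiral phosphine ligand would ionise A1 with loss of CO2 to an alkoxide/π-allylpalladium zwitterion; oxa-Michael addition to A2 and collapse of the malonate anion onto the allyl unit would give A3 with aryl and vinyl trans. In its favour, the ring, two bonds and the C2/C4 relation arise in one catalytic step from simple partners, and the absolute configuration is set by a ligand. On convergence and on the predictability of the ring-forming mechanism it is the equal or the better of the chosen plan. Against it here, the vinyl group on C4 has one carbon too many: it would have to be cleaved to an epimerisable aldehyde, arylated and deoxygenated beside the C2 benzylic ether. C3 is a gem-diester, so one ester must be removed, and the C3 centre, the one that must end up cis to C4, would be set by a protonation with no strong bias. The chosen plan has its weak point in the key step but needs four steps after it and brings the cis pair from an aldol reaction; Alternative 1 has the safer key step but a longer and stereochemically looser end game.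

Alternative 2: The cut removes the two exocyclic carbons on C3 and C4, both supplied by dichloroketene A5, which would add across C3=C4 of the dihydrofuran A4 from the face opposite the aryl group to give A6. In its favour, the cis fusion of the four-membered ring fixes the cis relation of the two side-chain carbons by geometry, which is at least as secure as the aldol/oxetane relay. The aryl group is present from the start and steers the facial selectivity, and a concerted [2+2] addition is mechanistically more predictable than a stepwise ylide shift. Against it, the C3=C4 bond of A4 is hardly polarised, so the orientation of the ketene (carbonyl carbon on C4) is not assured. Afterwards the cyclobutanone must be opened between the carbonyl and the CCl2 carbon, the CHCl2 group turned into CH2OH and the carboxyl carbon into ArCH2 by ketone formation and deoxygenation, all beside the C2 benzylic ether. The route is enantioselective only if A4 is made enantioenriched. The chosen plan carries the arylmethyl group intact from the first steps and ends four steps after the key step; Alternative 2 would need about twice as many operations after its key step, most of them redox adjustments.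

Alternative 3: The cut is at C2–C3 and at the bond from C4 to the benzylic CH2. The lithiated dithiane A7 would add to the β-carbon of the alkoxybutenolide A8 anti to the acetal alkoxy group, and the enolate would be trapped by the benzyl bromide A9 anti to the new substituent, giving A10. In its favour, three components are joined in one flask by well-understood steps and the acetal centre of A8 sets the absolute configuration. The trans lactone maps onto the cis tetrahydrofuran, because the lactone is later opened and the ring re-closed from the former carbonyl carbon (C5) onto C2, which exchanges ring and side-chain carbons at C3. On the proven reliability of every step this plan is the better of the two. Against it, after A10 there remain reduction of lactone and acetal, dithiane hydrolysis in the presence of electron-rich rings, ketone reduction, an acid-mediated ring closure in which C2 is set by a benzylic cation rather than by a reagent, and debenzylation; A7, A8 and A9 each have to be prepared. The overall step counts are similar. The chosen plan sets C2 in a catalyst-mediated coupling under neutral conditions and avoids the dithiane and the acid step, but it rests on a ring expansion whose regio- and stereochemical course is less certain than the conjugate addition–alkylation of A8.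

Key step: step 8

## Route

Step 1
Reactants: 1 3-hydroxy-4,5-dimethoxybenzaldehyde
Product: 2 3-(benzyloxy)-4,5-dimethoxybenzaldehyde
Conditions: BnBr, K2CO3, DMF, rt
Reagents that add atoms: benzyl bromide, BrCc1ccccc1
Why: Williamson ether synthesis on the phenoxide; the benzyl ether should survive every later base, carbene and photoredox step and is removed last.

Step 2
Reactants: 2 3-(benzyloxy)-4,5-dimethoxybenzaldehyde; 3 Meldrum's acid
Product: 6 3-[3-(benzyloxy)-4,5-dimethoxyphenyl]propanoic acid, via arylidene Meldrum's acid 4 (not isolated), via benzyl Meldrum's acid 5 (not isolated)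
Conditions: HCO2H/Et3N (5:2), 95 °C
Reagents that add atoms: water, O
Why: Knoevenagel condensation gives 4, formate transfers hydride to the arylidene to give 5, and hydrolysis with loss of acetone and CO2 leaves the propanoic acid; no hydrogenation catalyst is present, so the benzyl ether is not at risk.

Step 3
Reactants: 6 3-[3-(benzyloxy)-4,5-dimethoxyphenyl]propanoic acid; 7 (S)-4-benzyloxazolidin-2-one
Product: 9 (S)-4-benzyl-3-{3-[3-(benzyloxy)-4,5-dimethoxyphenyl]propanoyl}oxazolidin-2-one, via mixed pivalic anhydride 8 (not isolated)
Conditions: PivCl, Et3N, THF, −20 °C; then 7, LiCl, −20 °C → rt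
Reagents that add atoms: none
Why: N-acylation of the oxazolidinone through the mixed anhydride 8 under LiCl/Et3N activation; attack should occur at the unhindered acyl carbonyl of 8, not at the pivaloyl carbonyl.

Step 4
Reactants: 9 (S)-4-benzyl-3-{3-[3-(benzyloxy)-4,5-dimethoxyphenyl]propanoyl}oxazolidin-2-one; 10 (triisopropylsilyloxy)acetaldehyde
Product: 12 (4S)-4-benzyl-3-[(2S,3S)-2-{[3-(benzyloxy)-4,5-dimethoxyphenyl]methyl}-3-hydroxy-4-(triisopropylsilyloxy)butanoyl]oxazolidin-2-one, via dibutylboron Z-enolate 11 (not isolated)
Conditions: Bu2BOTf, iPr2NEt, CH2Cl2, −78 → 0 °C; 10, −78 → 0 °C; then H2O2, pH 7 buffer, MeOH, 0 °C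
Reagents that add atoms: none
Why: Evans syn-aldol: the Z-enolate 11 reacts through a chair Zimmerman–Traxler transition state in which the benzyl group of the auxiliary shields one enolate face, which sets both new centres (2S,3S, syn); these become C4 and C3 of the target.

Step 5
Reactants: 12 (4S)-4-benzyl-3-[(2S,3S)-2-{[3-(benzyloxy)-4,5-dimethoxyphenyl]methyl}-3-hydroxy-4-(triisopropylsilyloxy)butanoyl]oxazolidin-2-one
Product: 13 (2S,3R)-3-{[3-(benzyloxy)-4,5-dimethoxyphenyl]methyl}-1-(triisopropylsilyloxy)butane-2,4-diol
Conditions: LiBH4, MeOH (1 equiv), THF, 0 °C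
Reagents that add atoms: none
Why: Reductive removal of the auxiliary by hydride attack at the exocyclic imide carbonyl; neither stereocentre is involved and 7 is released for recovery.

Step 6
Reactants: 13 (2S,3R)-3-{[3-(benzyloxy)-4,5-dimethoxyphenyl]methyl}-1-(triisopropylsilyloxy)butane-2,4-diol
Product: 14 (2R,3S)-2-{[3-(benzyloxy)-4,5-dimethoxyphenyl]methyl}-3-hydroxy-4-(triisopropylsilyloxy)butyl 4-methylbenzenesulfonate
Conditions: TsCl, Et3N, DMAP (cat.), CH2Cl2, 0 °C
Reagents that add atoms: 4-toluenesulfonyl chloride, Cc1ccc(cc1)S(=O)(=O)Cl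
Why: Sulfonylation should discriminate the unhindered primary hydroxyl from the secondary hydroxyl, which is flanked by two branched carbons.

Step 7
Reactants: 14 (2R,3S)-2-{[3-(benzyloxy)-4,5-dimethoxyphenyl]methyl}-3-hydroxy-4-(triisopropylsilyloxy)butyl 4-methylbenzenesulfonate
Product: 15 (2S,3R)-3-{[3-(benzyloxy)-4,5-dimethoxyphenyl]methyl}-2-[(triisopropylsilyloxy)methyl]oxetane
Conditions: NaH, THF, 0 → 40 °C
Reagents that add atoms: none
Why: Intramolecular Williamson etherification (4-exo-tet): the secondary alkoxide displaces the primary tosylate, so both stereocentres are retained and the syn diol relation becomes the cis-2,3-disubstituted oxetane. The bulky triisopropylsilyl ether is used because a smaller silyl group could move to the alkoxide and free a primary alkoxide that would close a five-membered ring instead.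

Step 8
Reactants: 15 (2S,3R)-3-{[3-(benzyloxy)-4,5-dimethoxyphenyl]methyl}-2-[(triisopropylsilyloxy)methyl]oxetane; 16 ethyl diazoacetate
Product: 19 ethyl (2R,3S,4S)-4-{[3-(benzyloxy)-4,5-dimethoxyphenyl]methyl}-3-[(triisopropylsilyloxy)methyl]oxolane-2-carboxylate, via copper carbene 17 (not isolated), via oxonium ylide 18 (not isolated)
Conditions: Cu(MeCN)4PF6 (5 mol%), 4,4'-di-tert-butyl-2,2'-bipyridine (6 mol%), CH2Cl2, rt, 16 added over 8 h
Reagents that add atoms: none
Why: Cu(MeCN)4PF6 (monovalent copper) decomposes 16 to the electrophilic carbene 17, which is attacked by the exposed, Lewis-basic oxetane oxygen of 15 (the hindered silyl ether and the aryl ethers are much poorer donors) to give oxonium ylide 18. Release of four-ring strain then drives a [1,2] Stevens shift in which the O–C bond to the substituted ring carbon breaks and that carbon bonds to the ylide carbon, so O1–C2 and C2–C3 form and the oxetane grows into the tetrahydrofuran. The closest known reaction type is the copper-catalysed ring expansion of 2-substituted oxetanes by diazo esters; here the migrating carbon is a plain secondary alkyl carbon. The ring is closed by ring enlargement: the migrating carbon stays tethered to the ylide through C4–C5–O1 and recombines with it, which amounts to a five-membered closure by C–C bond formation. The new stereocentre C2 is set by approach of the migrating carbon to the less hindered face of the ylide carbon (ester trans to the C3 substituent), but its configuration is not needed because step 10 planarises C2, so either C2 epimer of 19 serves. Two selectivities matter: the substituted carbon must migrate instead of the ring CH2, which is favoured because it is the more substituted, more stable migrating terminus and its departure relieves the cis eclipsing strain; and it must migrate with retention, which is expected because the short-lived tethered pair should recombine faster than the carbon can invert. C4 is a spectator, so the cis C3/C4 relation from step 4 is carried through. Slow addition of 16 keeps carbene dimerisation down.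

Step 9
Reactants: 19 ethyl (2R,3S,4S)-4-{[3-(benzyloxy)-4,5-dimethoxyphenyl]methyl}-3-[(triisopropylsilyloxy)methyl]oxolane-2-carboxylate
Product: 20 (2R,3S,4S)-4-{[3-(benzyloxy)-4,5-dimethoxyphenyl]methyl}-3-[(triisopropylsilyloxy)methyl]oxolane-2-carboxylic acid
Conditions: LiOH, THF/MeOH/H2O, 0 °C → rt; then 1 M HCl to pH 4
Reagents that add atoms: lithium hydroxide, [Li+].[OH-]
Why: Saponification of an unhindered α-alkoxy ester; the alkyl silyl ether and the benzyl ether are stable to hydroxide, and any epimerisation at C2 is harmless because C2 is planarised in the next step.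

Step 10
Reactants: 20 (2R,3S,4S)-4-{[3-(benzyloxy)-4,5-dimethoxyphenyl]methyl}-3-[(triisopropylsilyloxy)methyl]oxolane-2-carboxylic acid; 21 5-bromo-1,2,3-trimethoxybenzene
Product: 22 triisopropyl{[(2R,3S,4S)-4-{[3-(benzyloxy)-4,5-dimethoxyphenyl]methyl}-2-(3,4,5-trimethoxyphenyl)oxolan-3-yl]methoxy}silane
Conditions: Ir[dF(CF3)ppy]2(dtbbpy)PF6 (1 mol%), NiCl2·glyme (10 mol%), 4,4'-di-tert-butyl-2,2'-bipyridine (15 mol%), Cs2CO3, DMF, blue LEDs, rt
Reagents that add atoms: none
Why: Metallaphotoredox decarboxylative arylation: excited Ir[dF(CF3)ppy]2(dtbbpy)PF6 oxidises the carboxylate, CO2 is lost, and the α-oxy C2 radical is intercepted by the divalent aryl–nickel species formed from 21 and zerovalent nickel; reductive elimination then forms the C2–aryl bond. The radical should be captured on the ring face away from the cis C3/C4 substituents, which gives the 2,3-trans product whatever the C2 configuration of 20.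

Step 11
Reactants: 22 triisopropyl{[(2R,3S,4S)-4-{[3-(benzyloxy)-4,5-dimethoxyphenyl]methyl}-2-(3,4,5-trimethoxyphenyl)oxolan-3-yl]methoxy}silane
Product: 23 [(2R,3S,4S)-4-{[3-(benzyloxy)-4,5-dimethoxyphenyl]methyl}-2-(3,4,5-trimethoxyphenyl)oxolan-3-yl]methanol
Conditions: Bu4NF, THF, 0 °C → rt
Reagents that add atoms: none
Why: Fluoride cleaves the Si–O bond by forming the strong Si–F bond; the ethers and the benzylic C2–O1 bond are inert to these conditions.

Step 12
Reactants: 23 [(2R,3S,4S)-4-{[3-(benzyloxy)-4,5-dimethoxyphenyl]methyl}-2-(3,4,5-trimethoxyphenyl)oxolan-3-yl]methanol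
Product: 24 [(2R,3S,4S)-4-[(3-hydroxy-4,5-dimethoxyphenyl)methyl]-2-(3,4,5-trimethoxyphenyl)oxolan-3-yl]methanol
Conditions: H2 (1 atm), Pd/C (10%), EtOAc, rt
Reagents that add atoms: none
Why: Catalytic hydrogenolysis of the aryl benzyl ether, which should be cleaved much faster than the cyclic benzylic C2–O1 bond in a neutral aprotic solvent; the reaction is stopped at full conversion.

## Compound list

1 | 3-hydroxy-4,5-dimethoxybenzaldehyde | COc1cc(C=O)cc(O)c1OC | starting material
2 | 3-(benzyloxy)-4,5-dimethoxybenzaldehyde | COc1cc(C=O)cc(OCc2ccccc2)c1OC | intermediate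
3 | Meldrum's acid (2,2-dimethyl-1,3-dioxane-4,6-dione) | CC1(C)OC(=O)CC(=O)O1 | starting material
4 | 5-[3-(benzyloxy)-4,5-dimethoxybenzylidene]-2,2-dimethyl-1,3-dioxane-4,6-dione (not isolated) | COc1cc(C=C2C(=O)OC(C)(C)OC2=O)cc(OCc2ccccc2)c1OC | intermediate
5 | 5-[3-(benzyloxy)-4,5-dimethoxybenzyl]-2,2-dimethyl-1,3-dioxane-4,6-dione (not isolated) | COc1cc(CC2C(=O)OC(C)(C)OC2=O)cc(OCc2ccccc2)c1OC | intermediate
6 | 3-[3-(benzyloxy)-4,5-dimethoxyphenyl]propanoic acid | COc1cc(CCC(=O)O)cc(OCc2ccccc2)c1OC | intermediate
7 | (S)-4-benzyloxazolidin-2-one | O=C1N[C@@H](Cc2ccccc2)CO1 | starting material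
8 | mixed anhydride of 6 and pivalic acid (not isolated) | COc1cc(CCC(=O)OC(=O)C(C)(C)C)cc(OCc2ccccc2)c1OC | intermediate
9 | (S)-4-benzyl-3-{3-[3-(benzyloxy)-4,5-dimethoxyphenyl]propanoyl}oxazolidin-2-one | O=C1OC[C@H](Cc2ccccc2)N1C(=O)CCc1cc(OC)c(OC)c(OCc2ccccc2)c1 | intermediate
10 | (triisopropylsilyloxy)acetaldehyde | CC(C)[Si](OCC=O)(C(C)C)C(C)C | starting material
11 | dibutylboron (Z)-enolate of 9 (not isolated) | CCCCB(CCCC)O/C(=C\Cc1cc(OC)c(OC)c(OCc2ccccc2)c1)N1C(=O)OC[C@@H]1Cc1ccccc1 | intermediate
12 | (4S)-4-benzyl-3-[(2S,3S)-2-{[3-(benzyloxy)-4,5-dimethoxyphenyl]methyl}-3-hydroxy-4-(triisopropylsilyloxy)butanoyl]oxazolidin-2-one | O=C1OC[C@H](Cc2ccccc2)N1C(=O)[C@@H](Cc1cc(OC)c(OC)c(OCc2ccccc2)c1)[C@H](O)CO[Si](C(C)C)(C(C)C)C(C)C | intermediate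
13 | (2S,3R)-3-{[3-(benzyloxy)-4,5-dimethoxyphenyl]methyl}-1-(triisopropylsilyloxy)butane-2,4-diol | OC[C@@H](Cc1cc(OC)c(OC)c(OCc2ccccc2)c1)[C@H](O)CO[Si](C(C)C)(C(C)C)C(C)C | intermediate
14 | (2R,3S)-2-{[3-(benzyloxy)-4,5-dimethoxyphenyl]methyl}-3-hydroxy-4-(triisopropylsilyloxy)butyl 4-methylbenzenesulfonate | Cc1ccc(cc1)S(=O)(=O)OC[C@@H](Cc1cc(OC)c(OC)c(OCc2ccccc2)c1)[C@H](O)CO[Si](C(C)C)(C(C)C)C(C)C | intermediate
15 | (2S,3R)-3-{[3-(benzyloxy)-4,5-dimethoxyphenyl]methyl}-2-[(triisopropylsilyloxy)methyl]oxetane (cis) | COc1cc(C[C@@H]2CO[C@@H]2CO[Si](C(C)C)(C(C)C)C(C)C)cc(OCc2ccccc2)c1OC | intermediate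
16 | ethyl diazoacetate | CCOC(=O)C=[N+]=[N-] | starting material
17 | copper carbene from 16, ligands omitted (not isolated) | CCOC(=O)C=[Cu+] | intermediate
18 | oxonium ylide of 15, copper-free form drawn (not isolated) | CCOC(=O)[CH-][O+]1C[C@@H](Cc2cc(OC)c(OC)c(OCc3ccccc3)c2)[C@H]1CO[Si](C(C)C)(C(C)C)C(C)C | intermediate
19 | ethyl (2R,3S,4S)-4-{[3-(benzyloxy)-4,5-dimethoxyphenyl]methyl}-3-[(triisopropylsilyloxy)methyl]oxolane-2-carboxylate (2,3-trans epimer drawn; the C2 epimer may accompany it) | COc1cc(C[C@@H]2CO[C@@H](C(=O)OCC)[C@@H]2CO[Si](C(C)C)(C(C)C)C(C)C)cc(OCc2ccccc2)c1OC | intermediate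
20 | (2R,3S,4S)-4-{[3-(benzyloxy)-4,5-dimethoxyphenyl]methyl}-3-[(triisopropylsilyloxy)methyl]oxolane-2-carboxylic acid (2,3-trans epimer drawn) | COc1cc(C[C@@H]2CO[C@@H](C(=O)O)[C@@H]2CO[Si](C(C)C)(C(C)C)C(C)C)cc(OCc2ccccc2)c1OC | intermediate
21 | 5-bromo-1,2,3-trimethoxybenzene | COc1cc(Br)cc(OC)c1OC | starting material
22 | triisopropyl{[(2R,3S,4S)-4-{[3-(benzyloxy)-4,5-dimethoxyphenyl]methyl}-2-(3,4,5-trimethoxyphenyl)oxolan-3-yl]methoxy}silane | COc1cc(C[C@@H]2CO[C@@H](c3cc(OC)c(OC)c(OC)c3)[C@@H]2CO[Si](C(C)C)(C(C)C)C(C)C)cc(OCc2ccccc2)c1OC | intermediate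
23 | [(2R,3S,4S)-4-{[3-(benzyloxy)-4,5-dimethoxyphenyl]methyl}-2-(3,4,5-trimethoxyphenyl)oxolan-3-yl]methanol | COc1cc(C[C@@H]2CO[C@@H](c3cc(OC)c(OC)c(OC)c3)[C@@H]2CO)cc(OCc2ccccc2)c1OC | intermediate
24 | [(2R,3S,4S)-4-[(3-hydroxy-4,5-dimethoxyphenyl)methyl]-2-(3,4,5-trimethoxyphenyl)oxolan-3-yl]methanol | COc1cc(C[C@@H]2CO[C@@H](c3cc(OC)c(OC)c(OC)c3)[C@@H]2CO)cc(O)c1OC | target

## Step count and least certain steps

Total step count: 12. Longest linear sequence: 12 steps (1 to 24); 3, 7, 10, 16 and 21 enter as purchased reagents.

Step 8 (key step). The most likely failure is loss of regiocontrol in the shift: the ring CH2 may migrate in place of the silyloxymethyl-bearing carbon, which has no aryl or alkynyl group to stabilise it. The second is partial loss of configuration at the migrating carbon if the opened, tethered intermediate lives long enough to rotate, which would erode the cis C3/C4 relation. Carbene dimerisation and attack on the electron-rich rings are lesser concerns. The fallback makes C2–C3 by displacement instead of an ylide shift and sets out from 13. Rh2(OAc)4-catalysed O–H insertion of 16 at the primary hydroxyl would give the glycolate ether F1. Mitsunobu inversion of the secondary alcohol with 4-nitrobenzoic acid (PPh3, diisopropyl azodicarboxylate) would give the ester F2, and K2CO3 in EtOH would free the inverted alcohol F3. MsCl/Et3N would give the mesylate F4. KN(SiMe3)2 in THF at −78 °C would then form the ester enolate, which displaces the mesylate in a 5-exo-tet closure; this second inversion gives net retention at C3, and the sequence comes back to the route at 19.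

Step 7. The most likely failure is transfer of the silyl group to the neighbouring alkoxide, followed by closure of a five-membered ring through the freed primary alkoxide. The four-membered closure is also slow because the two substituents become cis, which leaves time for fragmentation of the 1,3-alkoxy sulfonate. The fallback removes silicon from this stage and sets out from 9. The aldol reaction of step 4 with (4-methoxybenzyloxy)acetaldehyde F5 would give the adduct F6; LiBH4 would give the diol F7; TsCl would give the primary tosylate F8; NaH would close the 4-methoxybenzyl-protected oxetane F9. Oxidative removal of the 4-methoxybenzyl group with 2,3-dichloro-5,6-dicyano-1,4-benzoquinone in CH2Cl2/pH 7 buffer would give the oxetanylmethanol F10, and silylation (iPr3SiCl, imidazole) comes back to the route at 15.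

Step 10. The most likely failure is slow oxidative addition of the electron-rich bromide to zerovalent nickel, so that the C2 radical is consumed by reduction or dimerisation; incomplete facial selectivity in the radical capture is the second concern. The fallback is a thermal decarboxylative Negishi coupling of a redox-active ester and sets out from 20. N-hydroxyphthalimide and N,N'-diisopropylcarbodiimide would give the redox-active ester F11. The arylzinc chloride F12 would be made from 21 (n-BuLi, then ZnCl2). Coupling of F11 with F12 under NiCl2·glyme and 4,4'-di-tert-butyl-2,2'-bipyridine in THF/DMF comes back to the route at 22.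

Step 12. The most likely failure is over-reduction, that is hydrogenolytic opening of the benzylic C2–O1 bond once the aryl benzyl ether has gone. The fallback removes the benzyl group before C2 carries an aryl ring and sets out from 20. Hydrogenolysis (H2, Pd/C) at this stage, where no ring benzylic ether exists, would give the phenol acid F13. Silylation with excess iPr3SiCl/imidazole and mild aqueous K2CO3 work-up to hydrolyse the silyl ester would give the aryl silyl ether acid F14. Decarboxylative arylation with 21 as in step 10 would give the bis-silyl ether F15, and Bu4NF would remove both silyl groups and come back to the route at 24.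

## Further compounds

F1 | step 8 | ethyl 2-{[(2R,3S)-2-{[3-(benzyloxy)-4,5-dimethoxyphenyl]methyl}-3-hydroxy-4-(triisopropylsilyloxy)butyl]oxy}acetate | CCOC(=O)COC[C@@H](Cc1cc(OC)c(OC)c(OCc2ccccc2)c1)[C@H](O)CO[Si](C(C)C)(C(C)C)C(C)C
F2 | step 8 | (2R,3R)-3-{[3-(benzyloxy)-4,5-dimethoxyphenyl]methyl}-4-(2-ethoxy-2-oxoethoxy)-1-(triisopropylsilyloxy)butan-2-yl 4-nitrobenzoate | CCOC(=O)COC[C@@H](Cc1cc(OC)c(OC)c(OCc2ccccc2)c1)[C@@H](OC(=O)c1ccc(cc1)[N+](=O)[O-])CO[Si](C(C)C)(C(C)C)C(C)C
F3 | step 8 | ethyl 2-{[(2R,3R)-2-{[3-(benzyloxy)-4,5-dimethoxyphenyl]methyl}-3-hydroxy-4-(triisopropylsilyloxy)butyl]oxy}acetate | CCOC(=O)COC[C@@H](Cc1cc(OC)c(OC)c(OCc2ccccc2)c1)[C@@H](O)CO[Si](C(C)C)(C(C)C)C(C)C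
F4 | step 8 | ethyl 2-{[(2R,3R)-2-{[3-(benzyloxy)-4,5-dimethoxyphenyl]methyl}-3-(methanesulfonyloxy)-4-(triisopropylsilyloxy)butyl]oxy}acetate | CCOC(=O)COC[C@@H](Cc1cc(OC)c(OC)c(OCc2ccccc2)c1)[C@@H](OS(C)(=O)=O)CO[Si](C(C)C)(C(C)C)C(C)C
F5 | step 7 | (4-methoxybenzyloxy)acetaldehyde (purchased) | COc1ccc(COCC=O)cc1
F6 | step 7 | (4S)-4-benzyl-3-[(2S,3S)-2-{[3-(benzyloxy)-4,5-dimethoxyphenyl]methyl}-3-hydroxy-4-(4-methoxybenzyloxy)butanoyl]oxazolidin-2-one | O=C1OC[C@H](Cc2ccccc2)N1C(=O)[C@@H](Cc1cc(OC)c(OC)c(OCc2ccccc2)c1)[C@H](O)COCc1ccc(OC)cc1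
F7 | step 7 | (2S,3R)-3-{[3-(benzyloxy)-4,5-dimethoxyphenyl]methyl}-1-(4-methoxybenzyloxy)butane-2,4-diol | OC[C@@H](Cc1cc(OC)c(OC)c(OCc2ccccc2)c1)[C@H](O)COCc1ccc(OC)cc1
F8 | step 7 | (2R,3S)-2-{[3-(benzyloxy)-4,5-dimethoxyphenyl]methyl}-3-hydroxy-4-(4-methoxybenzyloxy)butyl 4-methylbenzenesulfonate | Cc1ccc(cc1)S(=O)(=O)OC[C@@H](Cc1cc(OC)c(OC)c(OCc2ccccc2)c1)[C@H](O)COCc1ccc(OC)cc1
F9 | step 7 | (2S,3R)-3-{[3-(benzyloxy)-4,5-dimethoxyphenyl]methyl}-2-[(4-methoxybenzyloxy)methyl]oxetane | COc1cc(C[C@@H]2CO[C@@H]2COCc2ccc(OC)cc2)cc(OCc2ccccc2)c1OC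
F10 | step 7 | [(2S,3R)-3-{[3-(benzyloxy)-4,5-dimethoxyphenyl]methyl}oxetan-2-yl]methanol | COc1cc(C[C@@H]2CO[C@@H]2CO)cc(OCc2ccccc2)c1OC
F11 | step 10 | 1,3-dioxoisoindolin-2-yl (2R,3S,4S)-4-{[3-(benzyloxy)-4,5-dimethoxyphenyl]methyl}-3-[(triisopropylsilyloxy)methyl]oxolane-2-carboxylate | COc1cc(C[C@@H]2CO[C@@H](C(=O)ON3C(=O)c4ccccc4C3=O)[C@@H]2CO[Si](C(C)C)(C(C)C)C(C)C)cc(OCc2ccccc2)c1OC
F12 | step 10 | (3,4,5-trimethoxyphenyl)zinc chloride | COc1cc([Zn]Cl)cc(OC)c1OC
F13 | step 12 | (2R,3S,4S)-4-[(3-hydroxy-4,5-dimethoxyphenyl)methyl]-3-[(triisopropylsilyloxy)methyl]oxolane-2-carboxylic acid | COc1cc(C[C@@H]2CO[C@@H](C(=O)O)[C@@H]2CO[Si](C(C)C)(C(C)C)C(C)C)cc(O)c1OC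
F14 | step 12 | (2R,3S,4S)-4-{[3,4-dimethoxy-5-(triisopropylsilyloxy)phenyl]methyl}-3-[(triisopropylsilyloxy)methyl]oxolane-2-carboxylic acid | COc1cc(C[C@@H]2CO[C@@H](C(=O)O)[C@@H]2CO[Si](C(C)C)(C(C)C)C(C)C)cc(O[Si](C(C)C)(C(C)C)C(C)C)c1OC
F15 | step 12 | (2R,3S,4S)-4-{[3,4-dimethoxy-5-(triisopropylsilyloxy)phenyl]methyl}-3-[(triisopropylsilyloxy)methyl]-2-(3,4,5-trimethoxyphenyl)oxolane | COc1cc(C[C@@H]2CO[C@@H](c3cc(OC)c(OC)c(OC)c3)[C@@H]2CO[Si](C(C)C)(C(C)C)C(C)C)cc(O[Si](C(C)C)(C(C)C)C(C)C)c1OC
A1 | alternative 1 | vinylethylene carbonate (4-vinyl-1,3-dioxolan-2-one) | C=CC1COC(=O)O1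
A2 | alternative 1 | dimethyl 2-(3,4,5-trimethoxybenzylidene)malonate | COC(=O)C(=Cc1cc(OC)c(OC)c(OC)c1)C(=O)OC
A3 | alternative 1 | dimethyl 2,4-trans-2-(3,4,5-trimethoxyphenyl)-4-vinyltetrahydrofuran-3,3-dicarboxylate, enantiomer drawn | C=C[C@@H]1CO[C@@H](c2cc(OC)c(OC)c(OC)c2)C1(C(=O)OC)C(=O)OC
A4 | alternative 2 | (R)-2-(3,4,5-trimethoxyphenyl)-2,5-dihydrofuran | C1=C[C@H](c2cc(OC)c(OC)c(OC)c2)OC1
A5 | alternative 2 | dichloroketene | ClC(Cl)=C=O
A6 | alternative 2 | 7,7-dichloro-2-(3,4,5-trimethoxyphenyl)-3-oxabicyclo[3.2.0]heptan-6-one, aryl exo | O=C1[C@@H]2CO[C@@H](c3cc(OC)c(OC)c(OC)c3)[C@@H]2C1(Cl)Cl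
A7 | alternative 3 | 2-(3,4,5-trimethoxyphenyl)-1,3-dithiane | COc1cc(C2SCCCS2)cc(OC)c1OC
A8 | alternative 3 | (5S)-5-(d-menthyloxy)-2(5H)-furanone | O=C1C=C[C@@H](O[C@H]2C[C@@H](C)CC[C@@H]2C(C)C)O1
A9 | alternative 3 | 3-(benzyloxy)-4,5-dimethoxybenzyl bromide | COc1cc(CBr)cc(OCc2ccccc2)c1OC
A10 | alternative 3 | trans,trans-α-[3-(benzyloxy)-4,5-dimethoxybenzyl]-β-[2-(3,4,5-trimethoxyphenyl)-1,3-dithian-2-yl]-γ-(menthyloxy)-γ-butyrolactone | O=C1O[C@H](O[C@H]2C[C@@H](C)CC[C@@H]2C(C)C)[C@@H](C2(c3cc(OC)c(OC)c(OC)c3)SCCCS2)[C@@H]1Cc1cc(OC)c(OC)c(OCc2ccccc2)c1
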